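**Retrosynthetic overview**

1. Disconnections: each ring C is cut [3+3] at C4–C4a and O1–C2, and the interflavan C4–C6 bond is cut to a flavan-4-yl cation plus a phenol. This leaves one pyrogallol-derived phenol (used twice) and a cis- and a trans-3-aryl-2,3-epoxy aldehyde.
2. Building blocks: pyrogallol 1 → phenol 2; aldehyde 3 + phosphonate 4 → Z-ester 5 → cis-glycidate 6 → cis-epoxy aldehyde 7; 3 + ylide 8 → enal 9 → trans-epoxy aldehyde 10.
3. Ring order (one flask): 2 + 7 close the upper ring C (11); the C4 cation of 11 takes a second 2 to make the C4–C6 bond (12); 12 + 10 close the lower ring C (13).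
4. Global desilylation of 13 gives the target 14.

Assumption: the SMILES is read as epioritin-(4β→6)-oritin-4α-ol, upper unit 2R,3R,4S (2,3-cis-3,4-trans), lower unit 2R,3S,4R (2,3-trans-3,4-trans); 3 is taken as a catalogue compound.

**Route**

Step 1
Reactants: 1 pyrogallol (benzene-1,2,3-triol)
Product: 2 2,2-di-tert-butyl-1,3,2-benzodioxasilol-4-ol (two adjacent OH of pyrogallol bridged by di-tert-butylsilylene; third OH free)
Conditions: t-Bu2Si(OTf)2 (1.0 equiv), 2,6-lutidine, DMF, 0 °C → rt
Reagents that add atoms: di-tert-butylsilyl bis(trifluoromethanesulfonate), CC(C)(C)[Si](OS(=O)(=O)C(F)(F)F)(OS(=O)(=O)C(F)(F)F)C(C)(C)C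
Why: Cyclic silylene formation can only bridge two adjacent phenolic oxygens in a five-membered ring, and either adjacent pair of the symmetric triol gives the same mono-phenol; no stereocentre is formed.

Step 2
Reactants: 3 4-(tert-butyldimethylsilyloxy)benzaldehyde; 4 ethyl 2-(diphenoxyphosphoryl)acetate
Product: 5 ethyl (Z)-3-[4-(tert-butyldimethylsilyloxy)phenyl]prop-2-enoate
Conditions: NaH, THF, −78 → 0 °C
Reagents that add atoms: none
Why: Ando-type Z-selective Horner–Wadsworth–Emmons olefination, in which the electron-poor diaryl phosphonate eliminates quickly from the kinetic adduct to give the Z-cinnamate (about 9:1; the E-isomer is removed by chromatography).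

Step 3
Reactants: 5 ethyl (Z)-3-[4-(tert-butyldimethylsilyloxy)phenyl]prop-2-enoate
Product: 6 ethyl (2S,3S)-3-[4-(tert-butyldimethylsilyloxy)phenyl]oxirane-2-carboxylate (cis-glycidate)
Conditions: (S,S)-[N,N'-bis(3,5-di-tert-butylsalicylidene)cyclohexane-1,2-diaminato]MnCl (5 mol%), NaOCl (aq, pH 11.3), 4-phenylpyridine N-oxide, CH2Cl2, 0–4 °C
Reagents that add atoms: sodium hypochlorite, [Na+].[O-]Cl
Why: Jacobsen–Katsuki epoxidation, for which aryl-conjugated cis-alkenes such as cis-cinnamates are the best substrates; side-on approach to the oxo-manganese salen species of the (S,S)-catalyst gives the (2S,3S)-cis-epoxide, and the minor trans-epoxide from stepwise collapse is removed by chromatography.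

Step 4
Reactants: 6 ethyl (2S,3S)-3-[4-(tert-butyldimethylsilyloxy)phenyl]oxirane-2-carboxylate
Product: 7 (2S,3S)-3-[4-(tert-butyldimethylsilyloxy)phenyl]oxirane-2-carbaldehyde (cis-epoxy aldehyde, used crude)
Conditions: i-Bu2AlH (1.05 equiv), CH2Cl2, −78 °C; aq potassium sodium tartrate
Reagents that add atoms: none
Why: Partial ester reduction, in which the tetrahedral aluminium hemiacetal is stable at −78 °C and collapses to the aldehyde only on work-up; the epoxide and both stereocentres are untouched.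

Step 5
Reactants: 3 4-(tert-butyldimethylsilyloxy)benzaldehyde; 8 (triphenylphosphoranylidene)acetaldehyde
Product: 9 (E)-3-[4-(tert-butyldimethylsilyloxy)phenyl]prop-2-enal
Conditions: PhMe, 80 °C
Reagents that add atoms: none
Why: Wittig olefination with a stabilised formyl ylide gives the E-enal under thermodynamic control of oxaphosphetane formation.

Step 6
Reactants: 9 (E)-3-[4-(tert-butyldimethylsilyloxy)phenyl]prop-2-enal
Product: 10 (2R,3S)-3-[4-(tert-butyldimethylsilyloxy)phenyl]oxirane-2-carbaldehyde (trans-epoxy aldehyde, used crude)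
Conditions: (R)-2-{bis[3,5-bis(trifluoromethyl)phenyl](trimethylsilyloxy)methyl}pyrrolidine (10 mol%), H2O2 (35% aq), CH2Cl2, rt
Reagents that add atoms: hydrogen peroxide, OO
Why: Organocatalytic nucleophilic epoxidation by iminium/enamine catalysis (Jørgensen-type): H2O2 adds to the β-carbon on the face left open by the bulky diaryl(silyloxy)methyl group and the enamine closes the ring, giving the trans-(2R,3S)-epoxide (the catalyst enantiomer is the one that delivers this sense).

Step 7
Reactants: 2 2,2-di-tert-butyl-1,3,2-benzodioxasilol-4-ol (two portions); 7 (2S,3S)-cis-epoxy aldehyde; 10 (2R,3S)-trans-epoxy aldehyde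
Product: 13 tetrasilyl-protected epioritin-(4β→6)-oritin-4α-ol (both 7,8-diols as di-tert-butylsilylene; both 4'-OH as TBS ethers; upper unit 2R,3R,4R; lower unit 2R,3S,4R), via silyl-protected epioritin-4β-ol 11 (not isolated), via C4-aryl flavan-3-ol phenol 12 (not isolated)
Conditions: 2 (1.0 equiv), n-Bu2Mg (0.55 equiv), PhMe–CH2Cl2, 0 °C, then 7, −20 → 40 °C; then 2 (2.0 equiv), MsOH (1.3 equiv), 4 Å MS, −40 → 0 °C; then n-Bu2Mg (1.7 equiv), 10 (2.2 equiv), −20 → 40 °C; aq NH4Cl
Reagents that add atoms: none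
Why: Proposed new method: the aryloxide Mg(OAr)2 of 2 adds through its only free ortho carbon to the Mg-bound aldehyde of 7 (closest known reaction: Casiraghi-type ortho-hydroxyalkylation of magnesium phenoxides), and the same aryloxide then opens the Mg-chelated 2,3-epoxy alkoxide 6-endo at the benzylic carbon with inversion, so the cis-epoxide gives the 2,3-cis ring of 11 (closest known: 6-endo phenol–epoxide cyclisation to flavan-3-ols); acid then ionises the 4-OH of 11 to the O1/7-O-stabilised flavan-4-yl cation, which a second 2 captures para to its free OH and trans to the 3-OH (4β, as in flavan-3,4-diol condensations to proanthocyanidins) to give 12; the new phenol repeats the annulation with 10 at its single free ortho carbon, chelation control (Cram-chelate addition to the α-oxygenated aldehyde) setting the 3,4-trans (4α) carbinol and inversion at the benzylic carbon of the trans-epoxide setting 2,3-trans.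

Step 8
Reactants: 13 tetrasilyl-protected epioritin-(4β→6)-oritin-4α-ol
Product: 14 (2R,3S,4R)-2-(4-hydroxyphenyl)-6-[(2R,3R,4S)-3,7,8-trihydroxy-2-(4-hydroxyphenyl)-3,4-dihydro-2H-chromen-4-yl]-3,4-dihydro-2H-chromene-3,4,7,8-tetrol (CNP0391561.5)
Conditions: Et3N·3HF, THF–MeCN (degassed), 0 °C → rt, Ar; Sephadex LH-20
Reagents that add atoms: none
Why: Fluoride cleavage of the six aryl O–Si bonds is driven by Si–F bond strength, and the nearly neutral amine–HF reagent leaves the acid-labile benzylic 4-OH, the interflavan bond and all six stereocentres untouched (hydrogenolysis is avoided because it would remove the 4-OH).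

**Compound list**

1 | pyrogallol | Oc1cccc(O)c1O | starting material
2 | 2,2-di-tert-butyl-1,3,2-benzodioxasilol-4-ol | CC(C)(C)[Si]1(Oc2cccc(O)c2O1)C(C)(C)C | intermediate
3 | 4-(tert-butyldimethylsilyloxy)benzaldehyde | O=Cc1ccc(O[Si](C)(C)C(C)(C)C)cc1 | starting material
4 | ethyl 2-(diphenoxyphosphoryl)acetate | CCOC(=O)CP(=O)(Oc1ccccc1)Oc1ccccc1 | starting material
5 | ethyl (Z)-3-[4-(tert-butyldimethylsilyloxy)phenyl]prop-2-enoate | CCOC(=O)/C=C\c1ccc(O[Si](C)(C)C(C)(C)C)cc1 | intermediate
6 | ethyl (2S,3S)-3-[4-(tert-butyldimethylsilyloxy)phenyl]oxirane-2-carboxylate | CCOC(=O)[C@H]1O[C@H]1c1ccc(O[Si](C)(C)C(C)(C)C)cc1 | intermediate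
7 | (2S,3S)-3-[4-(tert-butyldimethylsilyloxy)phenyl]oxirane-2-carbaldehyde | O=C[C@H]1O[C@H]1c1ccc(O[Si](C)(C)C(C)(C)C)cc1 | intermediate
8 | (triphenylphosphoranylidene)acetaldehyde | O=CC=P(c1ccccc1)(c1ccccc1)c1ccccc1 | starting material
9 | (E)-3-[4-(tert-butyldimethylsilyloxy)phenyl]prop-2-enal | O=C/C=C/c1ccc(O[Si](C)(C)C(C)(C)C)cc1 | intermediate
10 | (2R,3S)-3-[4-(tert-butyldimethylsilyloxy)phenyl]oxirane-2-carbaldehyde | O=C[C@@H]1O[C@H]1c1ccc(O[Si](C)(C)C(C)(C)C)cc1 | intermediate
11 | (2R,3R,4S)-2-[4-(tert-butyldimethylsilyloxy)phenyl]-7,8-(di-tert-butylsilanediyldioxy)chromane-3,4-diol (2,3-cis; chelation-derived 4β-OH drawn, either C4 epimer gives the same cation; present as its magnesium alkoxide) | CC(C)(C)[Si](C)(C)Oc1ccc(cc1)[C@H]1Oc2c(ccc3O[Si](C(C)(C)C)(C(C)(C)C)Oc23)[C@H](O)[C@H]1O | intermediate (not isolated)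
12 | (2R,3R,4R)-2-[4-(tert-butyldimethylsilyloxy)phenyl]-7,8-(di-tert-butylsilanediyldioxy)-4-(2,2-di-tert-butyl-4-hydroxy-1,3,2-benzodioxasilol-7-yl)chroman-3-ol (2,3-cis-3,4-trans, aryl on the β-face) | CC(C)(C)[Si](C)(C)Oc1ccc(cc1)[C@H]1Oc2c(ccc3O[Si](C(C)(C)C)(C(C)(C)C)Oc23)[C@H](c2ccc(O)c3O[Si](C(C)(C)C)(C(C)(C)C)Oc23)[C@H]1O | intermediate (not isolated)
13 | (2R,3S,4R)-2-[4-(tert-butyldimethylsilyloxy)phenyl]-7,8-(di-tert-butylsilanediyldioxy)-6-{(2R,3R,4R)-2-[4-(tert-butyldimethylsilyloxy)phenyl]-7,8-(di-tert-butylsilanediyldioxy)-3-hydroxychroman-4-yl}chromane-3,4-diol (same spatial arrangement as 14; the upper C4 descriptor is R only because silicon raises the priority of the lower aryl) | CC(C)(C)[Si](C)(C)Oc1ccc(cc1)[C@H]1Oc2c(ccc3O[Si](C(C)(C)C)(C(C)(C)C)Oc23)[C@H](c2cc3c(c4O[Si](C(C)(C)C)(C(C)(C)C)Oc24)O[C@H](c4ccc(O[Si](C)(C)C(C)(C)C)cc4)[C@@H](O)[C@@H]3O)[C@H]1O | intermediate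
14 | (2R,3S,4R)-2-(4-hydroxyphenyl)-6-[(2R,3R,4S)-3,7,8-trihydroxy-2-(4-hydroxyphenyl)-3,4-dihydro-2H-chromen-4-yl]-3,4-dihydro-2H-chromene-3,4,7,8-tetrol, epioritin-(4β→6)-oritin-4α-ol | Oc1ccc([C@H]2Oc3c(ccc(O)c3O)[C@H](c3cc4c(c(O)c3O)O[C@H](c3ccc(O)cc3)[C@@H](O)[C@@H]4O)[C@H]2O)cc1 | target

**Step count and risks**

Total steps: 8. Longest linear sequence: 5 steps (3 → 5 → 6 → 7 → 13 → 14).

Most likely to fail, in order:

Step 7. The risks are 5-exo instead of 6-endo epoxide opening, partial ionisation at the benzylic C2 of the electron-rich cis-epoxide (leaking to the 2,3-trans ring), incomplete chelation control at the lower C4, and the acid/base switches in one flask. Attack of the cation ortho instead of para to the free OH of 2 gives only the silylene-shifted isomer of 12, which can equilibrate to 12 under the basic third stage. The fallback replaces the one-flask double annulation by a convergent monomer coupling with thiophilic activation and sets out from 2, 7 and 10. 2 and 7 are annulated alone (n-Bu2Mg) and 11 is isolated; BnSH and SnCl4 (CH2Cl2, −20 °C) convert 11 into the 4β-benzylsulfanyl ether F1; separately 2 and 10 are annulated to silyl-protected oritin-4α-ol F2. AgBF4 (THF, 0 °C) then ionises F1 in the presence of excess F2, whose C6 attacks the cation trans to the 3-OH while its own 4-OH survives, and the route is rejoined at 13.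

Step 3. The silyloxy-substituted cis-cinnamate may give more trans-epoxide and lower ee than the parent ester, and step 4 can over-reduce. The fallback moves the epoxidation to the allylic alcohol and sets out from 5. i-Bu2AlH (2.2 equiv, −78 °C) gives the (Z)-allylic alcohol F3; Sharpless asymmetric epoxidation (Ti(OiPr)4, D-(−)-diethyl tartrate, t-BuOOH, 4 Å MS, −20 °C) gives the cis-epoxy alcohol F4; Dess–Martin oxidation (NaHCO3, CH2Cl2) returns to the route at 7.

Step 8. The free pyrogallol-type flavan-3,4-diol may ionise at C4 or oxidise during desilylation, and any 4-epimer from step 7 would be carried through. The fallback postpones the carbinol to the last step and sets out from 13. MnO2 (CH2Cl2, rt) oxidises only the benzylic 4-OH to give the flavanonol-terminated dimer F5; Et3N·3HF removes all silyl groups from this robust ketone to give the free phenolic flavanonol dimer F6; NaBH4 (EtOH, 0 °C, Ar) then delivers hydride to give the 3,4-trans diol, as in the classical preparation of flavan-3,4-diols from dihydroflavonols, and the route is rejoined at 14.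

**Further compounds**

F1 | step 7 | (2R,3S,4S)-4-benzylsulfanyl-2-[4-(tert-butyldimethylsilyloxy)phenyl]-7,8-(di-tert-butylsilanediyldioxy)chroman-3-ol (4β-benzylsulfanyl derivative of 11) | CC(C)(C)[Si](C)(C)Oc1ccc(cc1)[C@H]1Oc2c(ccc3O[Si](C(C)(C)C)(C(C)(C)C)Oc23)[C@H](SCc2ccccc2)[C@H]1O
F2 | step 7 | (2R,3S,4R)-2-[4-(tert-butyldimethylsilyloxy)phenyl]-7,8-(di-tert-butylsilanediyldioxy)chromane-3,4-diol (silyl-protected oritin-4α-ol) | c1cc2c(c3O[Si](C(C)(C)C)(C(C)(C)C)Oc13)O[C@H](c1ccc(O[Si](C)(C)C(C)(C)C)cc1)[C@@H](O)[C@@H]2O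
F3 | step 3 | (Z)-3-[4-(tert-butyldimethylsilyloxy)phenyl]prop-2-en-1-ol | OC/C=C\c1ccc(O[Si](C)(C)C(C)(C)C)cc1
F4 | step 3 | [(2R,3S)-3-[4-(tert-butyldimethylsilyloxy)phenyl]oxiran-2-yl]methanol (cis) | OC[C@H]1O[C@H]1c1ccc(O[Si](C)(C)C(C)(C)C)cc1
F5 | step 8 | 13 with the lower C4 carbinol oxidised to the ketone (lower unit a (2R,3R)-3-hydroxychroman-4-one) | CC(C)(C)[Si](C)(C)Oc1ccc(cc1)[C@H]1Oc2c(ccc3O[Si](C(C)(C)C)(C(C)(C)C)Oc23)[C@H](c2cc3c(c4O[Si](C(C)(C)C)(C(C)(C)C)Oc24)O[C@H](c4ccc(O[Si](C)(C)C(C)(C)C)cc4)[C@@H](O)C3=O)[C@H]1O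
F6 | step 8 | (2R,3R)-3,7,8-trihydroxy-2-(4-hydroxyphenyl)-6-[(2R,3R,4S)-3,7,8-trihydroxy-2-(4-hydroxyphenyl)chroman-4-yl]chroman-4-one | Oc1ccc([C@H]2Oc3c(ccc(O)c3O)[C@H](c3cc4c(c(O)c3O)O[C@H](c3ccc(O)cc3)[C@@H](O)C4=O)[C@H]2O)cc1
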